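**Retrosynthetic overview** (oxolane numbering: O1, C2 bears the guaiacyl ring, C3 and C4 bear the methyls, C5 bears the veratryl ring)
- Target 21 ⇒ silyl ether 20 ⇒ C2–aryl bond: arylzinc 18 (carries the whole 8-O-4' side chain; its two stereocenters come from ethyl (S)-lactate by Mitsunobu inversion and Felkin–Anh reduction) + 2-sulfonyloxolane 7, joined through oxocarbenium ion 19 by inside-face arylation.
- 7 ⇒ lactol 6 ⇒ homoallylic alcohol 4 + CO + H2: hydroxyl-directed branched hydroformylation makes C2 from CO, the C2–C3 bond and the C3 methyl branch, and the released γ-hydroxy aldehyde closes the ring; 4 ⇒ aldehyde 1 + (Z)-crotylboronate 2 (catalytic asymmetric syn-crotylation sets C5 and C4).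
- Enabling feature: C3 and C4 each carry a methyl and C2 is an acetal-level benzylic carbon, so O1–C5(aryl)–C4(CH3)–C3 is a syn-crotyl carbinol whose vinyl carbon (future C3) lies three bonds from the O1 hydroxyl; that hydroxyl can steer rhodium to C3 and then trap the new formyl carbon as the five-membered hemiacetal.
- Ring order: the three benzene rings are bought; the oxolane is the only ring made (step 2), and its C2–aryl bond follows in step 9.

Key step: step 2

Remark: 2 and 12 are taken as purchasable reagents, and the (S)-enantiomer of the phosphoric acid catalyst is assumed to deliver the crotyl group to the Si face of 1 (mirror image of the Re-face delivery of the (R)-catalyst).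

Step 1
Reactants: 1 3,4-dimethoxybenzaldehyde; 2 (Z)-crotylboronic acid pinacol ester
Product: 4 (1S,2R)-1-(3,4-dimethoxyphenyl)-2-methylbut-3-en-1-ol, via borate ester 3 (not isolated)
Conditions: (S)-3,3'-bis(2,4,6-triisopropylphenyl)-1,1'-binaphthyl-2,2'-diyl hydrogen phosphate (5 mol %), 4 Å MS, toluene, −30 °C; then H2O
Reagents that add atoms: none
Why: Chiral phosphoric acid-catalyzed crotylboration of an aldehyde through a closed six-membered chair transition state, in which the (Z)-geometry of 2 is transmitted to the syn relationship of the two new centers and the catalyst, hydrogen-bonded to a boronate oxygen and the formyl hydrogen, should expose the Si face of 1 to give the (1S,2R) isomer (future C5 and C4).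

Step 2
Reactants: 4 (1S,2R)-1-(3,4-dimethoxyphenyl)-2-methylbut-3-en-1-ol
Product: 6 (3R,4R,5S)-5-(3,4-dimethoxyphenyl)-3,4-dimethyloxolan-2-ol (anomeric mixture), via hydroxy aldehyde 5 (not isolated)
Conditions: Rh(acac)(CO)2 (2 mol %), Ph2POMe (10 mol %), 4 Å MS, CO/H2 (1:1, 40 bar), THF, 40 °C; then DBU (0.1 equiv), CH2Cl2, rt
Reagents that add atoms: carbon monoxide, [C-]#[O+]
Why: Ph2POMe exchanges reversibly with the C5 hydroxyl of 4 to give a substrate-bound phosphinite, which holds the monovalent rhodium hydride over the vinyl group so that hydrometalation passes through a six-membered P,C-chelate to the secondary alkyl at C3, and CO insertion with retention followed by hydrogenolysis releases hydroxy aldehyde 5; the closest known reaction type is the branched hydroformylation of homoallylic alcohols steered by a catalytic, reversibly bound phosphinite directing group, which gives γ-lactols. The oxolane ring then closes by 5-exo-trig addition of the C5 hydroxyl to the formyl carbon (hemiacetal formation), the ring bond C2–C3 having been made in the carbonyl insertion. The new stereocenter C3 is controlled by the adjacent C4: in the chelate the C4–H bond eclipses the alkene to minimize allylic 1,3-strain and rhodium adds to the face away from the C4 methyl, which leads to the 3,4-trans (3R) isomer, and because C3 is α to the formyl group of 5 the DBU treatment should converge any cis epimer onto this thermodynamically preferred isomer. C4 and C5 are not touched, and the anomeric carbon C2 is left as a mixture because it is made planar again in the arylation of step 9. The step needs branched over linear regioselectivity (five- instead of six-membered lactol) and chemoselectivity over alkene hydrogenation or isomerization; the first is secured by the hydroxyl placed three bonds from the internal vinyl carbon, the second by the mild temperature under CO pressure.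

Step 3
Reactants: 6 (3R,4R,5S)-5-(3,4-dimethoxyphenyl)-3,4-dimethyloxolan-2-ol
Product: 7 (3R,4R,5S)-2-(benzenesulfonyl)-5-(3,4-dimethoxyphenyl)-3,4-dimethyloxolane (anomeric mixture)
Conditions: PhSO2H (1.5 equiv), CaCl2, CH2Cl2, rt
Reagents that add atoms: benzenesulfinic acid, O=S(O)c1ccccc1
Why: Acid-mediated condensation of the lactol with benzenesulfinic acid (exchange of the anomeric hydroxyl for the S-bound sulfinate with loss of water, which CaCl2 takes up) should give the bench-stable 2-sulfonyl cyclic ether as a storable substrate for the anomeric arylation of step 9, with C3, C4 and C5 untouched and the anomeric mixture of no consequence.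

Step 4
Reactants: 8 4-bromo-2-methoxyphenol; 9 ethyl (S)-lactate
Product: 10 ethyl (R)-2-(4-bromo-2-methoxyphenoxy)propanoate
Conditions: PPh3, DIAD, THF, 0 °C → rt
Reagents that add atoms: none
Why: Mitsunobu etherification of the acidic phenol with the secondary lactate hydroxyl proceeds by SN2 displacement of the oxyphosphonium with inversion, turning the (S)-lactate center into the (R)-aryl ether that becomes the ether-bearing carbon of the side chain.

Step 5
Reactants: 10 ethyl (R)-2-(4-bromo-2-methoxyphenoxy)propanoate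
Product: 11 (R)-2-(4-bromo-2-methoxyphenoxy)-N-methoxy-N-methylpropanamide
Conditions: MeNH(OMe)·HCl (1.5 equiv), i-PrMgCl (3.0 equiv), THF, −20 °C; aq NH4Cl
Reagents that add atoms: N,O-dimethylhydroxylamine hydrochloride, CNOC.Cl
Why: Weinreb amide formation by aminolysis of the ester with the chloromagnesium amide made in the flask, a weakly basic nucleophile that at low temperature should leave the α-aryloxy stereocenter and the aryl bromide untouched.

Step 6
Reactants: 11 (R)-2-(4-bromo-2-methoxyphenoxy)-N-methoxy-N-methylpropanamide; 12 3,4-dimethoxyphenylmagnesium bromide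
Product: 14 (R)-2-(4-bromo-2-methoxyphenoxy)-1-(3,4-dimethoxyphenyl)propan-1-one, via magnesium hemiaminal 13 (not isolated)
Conditions: THF, −10 → 0 °C; then cold 1 M HCl
Reagents that add atoms: none
Why: Weinreb ketone synthesis, in which the aryl Grignard reagent adds once to give the chelated tetrahedral intermediate 13 that shields the α-center from enolization and collapses to the ketone only on acidic quench, so that no stereocenter is formed or lost.

Step 7
Reactants: 14 (R)-2-(4-bromo-2-methoxyphenoxy)-1-(3,4-dimethoxyphenyl)propan-1-one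
Product: 15 (1R,2R)-2-(4-bromo-2-methoxyphenoxy)-1-(3,4-dimethoxyphenyl)propan-1-ol
Conditions: polystyrene-bound trimethylammonium borohydride (Amberlite IRA-400, BH4− form), MeOH, 0 °C
Reagents that add atoms: none
Why: Felkin–Anh reduction with a borohydride whose ammonium counter-ion cannot chelate, so that hydride attacks anti to the electronegative aryloxy substituent and past the α-hydrogen, which should set the new carbinol center syn to the ether oxygen and give the (1R,2R) threo alcohol.

Step 8
Reactants: 15 (1R,2R)-2-(4-bromo-2-methoxyphenoxy)-1-(3,4-dimethoxyphenyl)propan-1-ol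
Product: 16 tert-butyl{[(1R,2R)-2-(4-bromo-2-methoxyphenoxy)-1-(3,4-dimethoxyphenyl)propyl]oxy}dimethylsilane
Conditions: TBSOTf, 2,6-lutidine, CH2Cl2, 0 °C
Reagents that add atoms: tert-butyldimethylsilyl triflate, CC(C)(C)[Si](C)(C)OS(=O)(=O)C(F)(F)F
Why: Silylation of the secondary benzylic alcohol with a silyl triflate and a hindered base masks the only acidic proton before metalation and affects no stereocenter.

Step 9
Reactants: 16 tert-butyl{[(1R,2R)-2-(4-bromo-2-methoxyphenoxy)-1-(3,4-dimethoxyphenyl)propyl]oxy}dimethylsilane; 7 (3R,4R,5S)-2-(benzenesulfonyl)-5-(3,4-dimethoxyphenyl)-3,4-dimethyloxolane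
Product: 20 tert-butyl{[(1R,2R)-1-(3,4-dimethoxyphenyl)-2-{4-[(2S,3R,4R,5S)-5-(3,4-dimethoxyphenyl)-3,4-dimethyloxolan-2-yl]-2-methoxyphenoxy}propyl]oxy}dimethylsilane, via aryllithium 17 (not isolated), via arylzinc bromide 18 (not isolated), via oxocarbenium ion 19 (not isolated)
Conditions: 16 (1.5 equiv), n-BuLi, THF, −78 °C; ZnBr2, −78 → 0 °C; then 7, THF, 0 °C → rt; aq NH4Cl
Reagents that add atoms: none
Why: Bromine–lithium exchange and transmetalation give arylzinc 18, and ZnBr2-assisted loss of sulfinate from sulfone 7 gives oxocarbenium ion 19, which should be arylated as in known organozinc additions to 2-sulfonyl cyclic ethers, by attack on the inside face of the envelope that has the C4 methyl pseudo-equatorial, so that the aryl group ends up anti to the C4 methyl and cis to the C3 methyl and C2 is set as (S) in the 2,3-cis-3,4-trans-4,5-cis oxolane.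

Step 10
Reactants: 20 silyl ether of the target
Product: 21 (1R,2R)-1-(3,4-dimethoxyphenyl)-2-{4-[(2S,3R,4R,5S)-5-(3,4-dimethoxyphenyl)-3,4-dimethyloxolan-2-yl]-2-methoxyphenoxy}propan-1-ol
Conditions: Bu4NF, THF, 0 °C → rt
Reagents that add atoms: none
Why: Fluoride-mediated desilylation under non-acidic conditions should free the carbinol while leaving the acid-sensitive bis-benzylic oxolane and all six stereocenters untouched.

**Compound list**
1 | 3,4-dimethoxybenzaldehyde | COc1ccc(C=O)cc1OC | starting material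
2 | (Z)-crotylboronic acid pinacol ester | C/C=C\CB1OC(C)(C)C(C)(C)O1 | starting material
3 | 2-{[(1S,2R)-1-(3,4-dimethoxyphenyl)-2-methylbut-3-en-1-yl]oxy}-4,4,5,5-tetramethyl-1,3,2-dioxaborolane (borate ester) | CC1(C)OB(O[C@H](c2ccc(OC)c(OC)c2)[C@H](C)C=C)OC1(C)C | intermediate
4 | (1S,2R)-1-(3,4-dimethoxyphenyl)-2-methylbut-3-en-1-ol | COc1ccc([C@@H](O)[C@H](C)C=C)cc1OC | intermediate
5 | (2R,3R,4S)-4-(3,4-dimethoxyphenyl)-4-hydroxy-2,3-dimethylbutanal (hydroxy aldehyde) | COc1ccc([C@@H](O)[C@H](C)[C@@H](C)C=O)cc1OC | intermediate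
6 | (3R,4R,5S)-5-(3,4-dimethoxyphenyl)-3,4-dimethyloxolan-2-ol (anomeric mixture) | OC1O[C@H](c2ccc(OC)c(OC)c2)[C@H](C)[C@H]1C | intermediate
7 | (3R,4R,5S)-2-(benzenesulfonyl)-5-(3,4-dimethoxyphenyl)-3,4-dimethyloxolane (anomeric mixture) | O=S(=O)(c1ccccc1)C1O[C@H](c2ccc(OC)c(OC)c2)[C@H](C)[C@H]1C | intermediate
8 | 4-bromo-2-methoxyphenol | COc1cc(Br)ccc1O | starting material
9 | ethyl (S)-lactate | C[C@H](O)C(=O)OCC | starting material
10 | ethyl (R)-2-(4-bromo-2-methoxyphenoxy)propanoate | C[C@@H](Oc1ccc(Br)cc1OC)C(=O)OCC | intermediate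
11 | (R)-2-(4-bromo-2-methoxyphenoxy)-N-methoxy-N-methylpropanamide | C[C@@H](Oc1ccc(Br)cc1OC)C(=O)N(C)OC | intermediate
12 | 3,4-dimethoxyphenylmagnesium bromide | COc1ccc([Mg]Br)cc1OC | starting material
13 | bromomagnesium alkoxide of the tetrahedral adduct of 11 and 12 (magnesium hemiaminal) | C[C@@H](Oc1ccc(Br)cc1OC)C(O[Mg]Br)(N(C)OC)c1ccc(OC)c(OC)c1 | intermediate
14 | (R)-2-(4-bromo-2-methoxyphenoxy)-1-(3,4-dimethoxyphenyl)propan-1-one | C[C@@H](Oc1ccc(Br)cc1OC)C(=O)c1ccc(OC)c(OC)c1 | intermediate
15 | (1R,2R)-2-(4-bromo-2-methoxyphenoxy)-1-(3,4-dimethoxyphenyl)propan-1-ol | COc1ccc([C@@H](O)[C@@H](C)Oc2ccc(Br)cc2OC)cc1OC | intermediate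
16 | tert-butyl{[(1R,2R)-2-(4-bromo-2-methoxyphenoxy)-1-(3,4-dimethoxyphenyl)propyl]oxy}dimethylsilane | COc1ccc([C@@H](O[Si](C)(C)C(C)(C)C)[C@@H](C)Oc2ccc(Br)cc2OC)cc1OC | intermediate
17 | aryllithium from 16 | COc1ccc([C@@H](O[Si](C)(C)C(C)(C)C)[C@@H](C)Oc2ccc([Li])cc2OC)cc1OC | intermediate
18 | arylzinc bromide from 16 | COc1ccc([C@@H](O[Si](C)(C)C(C)(C)C)[C@@H](C)Oc2ccc([Zn]Br)cc2OC)cc1OC | intermediate
19 | (2S,3R,4R)-2-(3,4-dimethoxyphenyl)-3,4-dimethyl-3,4-dihydro-2H-furan-1-ium (oxocarbenium ion) | C1=[O+][C@H](c2ccc(OC)c(OC)c2)[C@H](C)[C@H]1C | intermediate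
20 | tert-butyl{[(1R,2R)-1-(3,4-dimethoxyphenyl)-2-{4-[(2S,3R,4R,5S)-5-(3,4-dimethoxyphenyl)-3,4-dimethyloxolan-2-yl]-2-methoxyphenoxy}propyl]oxy}dimethylsilane | COc1ccc([C@@H](O[Si](C)(C)C(C)(C)C)[C@@H](C)Oc2ccc([C@H]3O[C@H](c4ccc(OC)c(OC)c4)[C@H](C)[C@H]3C)cc2OC)cc1OC | intermediate
21 | (1R,2R)-1-(3,4-dimethoxyphenyl)-2-{4-[(2S,3R,4R,5S)-5-(3,4-dimethoxyphenyl)-3,4-dimethyloxolan-2-yl]-2-methoxyphenoxy}propan-1-ol | COc1ccc([C@@H](O)[C@@H](C)Oc2ccc([C@H]3O[C@H](c4ccc(OC)c(OC)c4)[C@H](C)[C@H]3C)cc2OC)cc1OC | target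

Total step count: 10 steps.
Longest linear sequence: 7 steps (8 → 21 through steps 4–10); the oxolane branch (1 → 7) is 3 steps.

**Steps most likely to fail**

Step 2. Exchange of the hindered secondary benzylic hydroxyl with the phosphinite may be slow, so that undirected hydroformylation takes over (loss of branch selectivity, alkene isomerization), and control at C3 may be incomplete. The fallback sets out from 4 and returns at 6 by building C2 and the C3 methyl separately. Anti-Markovnikov hydroboration–oxidation (9-BBN, then NaOH/H2O2) should give (1S,2R)-1-(3,4-dimethoxyphenyl)-2-methylbutane-1,4-diol F1. Oxidative lactonization of the primary alcohol (TEMPO, PhI(OAc)2) should give (4R,5S)-5-(3,4-dimethoxyphenyl)-4-methyloxolan-2-one F2. Enolate methylation (LiN(i-Pr)2, MeI, THF, −78 °C) anti to the C4 methyl and the C5 aryl group should give (3R,4R,5S)-5-(3,4-dimethoxyphenyl)-3,4-dimethyloxolan-2-one F3. Half-reduction with i-Bu2AlH at −78 °C then delivers lactol 6.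

Step 9. Metalation of the functionalized bromide may be incomplete, the silyl-protected organometallic may decompose before it meets the oxocarbenium ion, or facial selectivity may erode with the bulky nucleophile. The fallback sets out from 7 and returns at 21 by coupling a simple aryl nucleophile and building the side chain afterwards. [4-(Benzyloxy)-3-methoxyphenyl]zinc bromide F4 (from purchased 1-(benzyloxy)-4-bromo-2-methoxybenzene, Mg, then ZnBr2) is added to 7 to give (2S,3R,4R,5S)-2-[4-(benzyloxy)-3-methoxyphenyl]-5-(3,4-dimethoxyphenyl)-3,4-dimethyloxolane F5. Hydrogenolysis (H2, Pd/C, EtOAc) gives 4-[(2S,3R,4R,5S)-5-(3,4-dimethoxyphenyl)-3,4-dimethyloxolan-2-yl]-2-methoxyphenol F6. Mitsunobu reaction with 9 gives ethyl (R)-2-{4-[(2S,3R,4R,5S)-5-(3,4-dimethoxyphenyl)-3,4-dimethyloxolan-2-yl]-2-methoxyphenoxy}propanoate F7. Aminolysis as in step 5 gives (R)-2-{4-[(2S,3R,4R,5S)-5-(3,4-dimethoxyphenyl)-3,4-dimethyloxolan-2-yl]-2-methoxyphenoxy}-N-methoxy-N-methylpropanamide F8. Addition of 12 gives (R)-1-(3,4-dimethoxyphenyl)-2-{4-[(2S,3R,4R,5S)-5-(3,4-dimethoxyphenyl)-3,4-dimethyloxolan-2-yl]-2-methoxyphenoxy}propan-1-one F9, and the non-chelating borohydride reduction of step 7 gives 21.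

Step 7. Partial chelation-controlled hydride delivery may erode the threo selectivity, and the α-aryloxy center may epimerize under basic conditions. The fallback sets out from 11 and returns at 15 by setting the carbinol center in a C–C bond formation instead of a reduction. LiAlH4 (THF, −78 °C) reduces 11 to (R)-2-(4-bromo-2-methoxyphenoxy)propanal F10, which is used at once. Addition of 12 in the presence of MgBr2·OEt2 (CH2Cl2, −78 °C) should follow the Cram-chelate model (attack past the α-hydrogen of the five-membered chelate) and give the syn, (1R,2R) alcohol 15.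

**Further compounds**
F1 | step 2 | (1S,2R)-1-(3,4-dimethoxyphenyl)-2-methylbutane-1,4-diol | COc1ccc([C@@H](O)[C@H](C)CCO)cc1OC
F2 | step 2 | (4R,5S)-5-(3,4-dimethoxyphenyl)-4-methyloxolan-2-one | O=C1O[C@H](c2ccc(OC)c(OC)c2)[C@H](C)C1
F3 | step 2 | (3R,4R,5S)-5-(3,4-dimethoxyphenyl)-3,4-dimethyloxolan-2-one | O=C1O[C@H](c2ccc(OC)c(OC)c2)[C@H](C)[C@H]1C
F4 | step 9 | [4-(benzyloxy)-3-methoxyphenyl]zinc bromide | COc1cc([Zn]Br)ccc1OCc1ccccc1
F5 | step 9 | (2S,3R,4R,5S)-2-[4-(benzyloxy)-3-methoxyphenyl]-5-(3,4-dimethoxyphenyl)-3,4-dimethyloxolane | COc1cc([C@H]2O[C@H](c3ccc(OC)c(OC)c3)[C@H](C)[C@H]2C)ccc1OCc1ccccc1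
F6 | step 9 | 4-[(2S,3R,4R,5S)-5-(3,4-dimethoxyphenyl)-3,4-dimethyloxolan-2-yl]-2-methoxyphenol | COc1cc([C@H]2O[C@H](c3ccc(OC)c(OC)c3)[C@H](C)[C@H]2C)ccc1O
F7 | step 9 | ethyl (R)-2-{4-[(2S,3R,4R,5S)-5-(3,4-dimethoxyphenyl)-3,4-dimethyloxolan-2-yl]-2-methoxyphenoxy}propanoate | C[C@@H](Oc1ccc([C@H]2O[C@H](c3ccc(OC)c(OC)c3)[C@H](C)[C@H]2C)cc1OC)C(=O)OCC
F8 | step 9 | (R)-2-{4-[(2S,3R,4R,5S)-5-(3,4-dimethoxyphenyl)-3,4-dimethyloxolan-2-yl]-2-methoxyphenoxy}-N-methoxy-N-methylpropanamide | C[C@@H](Oc1ccc([C@H]2O[C@H](c3ccc(OC)c(OC)c3)[C@H](C)[C@H]2C)cc1OC)C(=O)N(C)OC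
F9 | step 9 | (R)-1-(3,4-dimethoxyphenyl)-2-{4-[(2S,3R,4R,5S)-5-(3,4-dimethoxyphenyl)-3,4-dimethyloxolan-2-yl]-2-methoxyphenoxy}propan-1-one | C[C@@H](Oc1ccc([C@H]2O[C@H](c3ccc(OC)c(OC)c3)[C@H](C)[C@H]2C)cc1OC)C(=O)c1ccc(OC)c(OC)c1
F10 | step 7 | (R)-2-(4-bromo-2-methoxyphenoxy)propanal | C[C@@H](Oc1ccc(Br)cc1OC)C=O
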